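(The readings come from a simulation for an exercise.)

Follow the leak. Your hunch that target still leads violet at its late reading fails on this reckoning, though green goes your way.

| setting | gamma | beta | green | violet |
|---|---|---|---|---|
| substrate | 0.26 M (fed, over 5.0 h) | 0.26 M (fed, over 5.0 h) | 0.26 M (fed, over 5.0 h) | 0.26 M (fed, over 5.0 h) |
| capture agent | 0.0087 M | 0.019 M | 0.0130 M | 0.0130 M |
| remark | run made earlier; the fed solution adds 0.10 times the starting volume | run made earlier; the fed solution adds 0.10 times the starting volume | the fed solution adds 0.10 times the starting volume | the fed solution adds 0.10 times the starting volume |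
| time |  |  | 5.0 h | 15 h |

| run | time / h | open intermediate / % | substrate / % | target / % | trapped intermediate / % | isomer of the product / % |
|---|---|---|---|---|---|---|
| gamma | 0.500 | 6.3 | 1.9 | 1.1 | 0.4 | 0 |
| gamma | 0.667 | 7.8 | 2.5 | 2.5 | 0 | 0 |
| gamma | 1.00 | 11.5 | 0.9 | 5.8 | 1.0 | 0.3 |
| gamma | 1.50 | 15.3 | 2.1 | 10.7 | 0 | 1.0 |
| gamma | 2.50 | 21.5 | 1.4 | 21.9 | 0 | 4.1 |
| gamma | 4.00 | 31.2 | 1.3 | 37.5 | 0 | 10.1 |
| gamma | 6.00 | 30.5 | 0 | 50.8 | 2.0 | 16.5 |
| beta | 0.833 | 9.9 | 2.8 | 4.5 | 0.2 | 0 |
| beta | 1.50 | 15.5 | 1.2 | 11.1 | 0.4 | 2.1 |
| beta | 2.50 | 22.6 | 1.7 | 20.5 | 1.3 | 3.6 |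
| beta | 3.00 | 25.6 | 2.2 | 25.9 | 1.1 | 5.6 |
| beta | 4.00 | 30.1 | 0.8 | 37.1 | 2.3 | 9.6 |
| beta | 5.00 | 36.1 | 2.0 | 46.0 | 2.7 | 13.4 |
| beta | 6.00 | 29.7 | 0.8 | 50.9 | 2.8 | 17.1 |

(readings scatter by 0.5 percentage points)

- charges are per starting volume, the dose included; the dosed solution carries all of it
- reactions considered so far: open intermediate <-> isomer of the product; substrate -> open intermediate; open intermediate + capture agent -> trapped intermediate; open intermediate <-> target
- percentages count the whole charge, also what has not yet gone in

* which of these there is most of at the end, counted by the substrate in it, green (substrate / isomer of the product / open intermediate / trapped intermediate / target)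
* which of these there is most of at the end, counted by the substrate in it, violet (substrate / isomer of the product / open intermediate / trapped intermediate / target)
* final amount of the leader among these, as a percentage of the substrate charged, in green
* final amount of the leader among these, as a percentage of the substrate charged, in violet

The capture agent differs by a factor of 2.18 between the earlier runs, yet target at 6.00 h differs by 0.1 percentage points against a scatter of 0.5 points. So the beta run serves as a stand-in for target, open intermediate and isomer in both new flasks. Its row at 5.00 h is the reckoning for green: target 46.0%, open intermediate 36.1%, isomer 13.4%.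

Violet needs a rate. Between 4.00 h and 6.00 h the beta run's isomer grows at k = 0.125 h⁻¹ per unit of open intermediate. At 6.00 h, after the feed, the beta run's pool M of target plus open intermediate reads 80.6%, with an open share s of 36.8%, here taken as constant. The leak constant λ = ks, the fraction of the pool passing to isomer per hour, is 0.0462 h⁻¹.

Over the 9.00 h left, a pool held at M gives 33.5%, so the first round puts isomer at 50.6%. But that loss leaves a pool of 47.1%, so the first round overcharged. Putting the mean of the two pools back in gives 26.6%, so the second round puts isomer at 43.7%. Target is then 34.1%, below isomer.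

The forecast gives target at 46% in green and isomer of the product at 41% in violet, lower than this second round, and warns that “any isomer reversal would narrow it”.

Green ends with target at 46.7%, violet with isomer of the product at 41.2%.

    open intermediate ⇌ isomer of the product (K = 9.19, k = 0.00217 min⁻¹)
    substrate → open intermediate (k = 0.168 min⁻¹)
    open intermediate + capture agent → trapped intermediate (k = 0.0268 M⁻¹ min⁻¹)
    open intermediate ⇌ target (K = 1.70, k = 0.0184 min⁻¹)

In violet, open intermediate and target relax by their own step alone with a half-life of 0.395 h, shorter than the 4.80 h of open intermediate and isomer by theirs: a pre-equilibrium. Taken to violet's neighbour read at 10 h, λ over 4.00 h gives a second-round gain of 13.5%, so isomer 30.6% and target 42.4%. That neighbour holds isomer 29.7% and target 43.4%.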